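**Retrosynthetic overview**
1. The target comes from its four-fold aryl silyl ether by weakly acidic fluoride desilylation, so the cis-dihydrofuran never meets base.
2. Rings B and A are made in one flask: a chiral dirhodium carbene inserts into the benzylic C–H of a 4-O-benzyl ether (ring B, both stereocentres, cis), then the C-3 dioxinone is opened thermally to an acylketene that adds a ketene bis-silyl acetal in a [4+2] sense (ring A).
3. The diazo precursor comes from diazo transfer to a pyranonyl–CH2–dioxinone, itself made by Mitsunobu O-benzylation after C-3 reductive alkylation of the ring C pyranone with dioxinone-6-carbaldehyde.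
4. Ring C (6-aryl-4-hydroxy-2-pyranone) comes from the silyl enol ether of 3',4'-dihydroxyacetophenone and malonyl dichloride.
5. Ring order: C first, then B and A together.

Assumption: the SMILES is read literally as (2R,3S), which places the C-2 aryl and C-3 pyranonyl groups cis; the catalyst antipode that furnishes this series is the one used in step 10 (its mirror image gives the enantiomer, so the sense is fixed on the first analytical run).

TBS = tert-butyldimethylsilyl throughout.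

Step 1
Reactants: 1 1-(3,4-dihydroxyphenyl)ethan-1-one
Product: 2 tert-butyl{[1-(3,4-bis(TBSO)phenyl)ethenyl]oxy}dimethylsilane
Conditions: TBSOTf (3.3 equiv), Et3N (4 equiv), CH2Cl2, 0 → 23 °C
Reagents that add atoms: tert-butyldimethylsilyl trifluoromethanesulfonate, CC(C)(C)[Si](C)(C)OS(=O)(=O)C(F)(F)F
Why: Silyl triflate with amine base silylates both phenols and converts the methyl ketone into its silyl enol ether in one pot (soft enolisation); no stereocentre is formed.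

Step 2
Reactants: 2 tris-silyl enol ether; 3 malonyl dichloride
Product: 4 6-[3,4-bis(TBSO)phenyl]-4-hydroxy-2H-pyran-2-one
Conditions: Et2O, −78 → 0 °C, 3 h
Reagents that add atoms: none
Why: Effenberger-type pyranone annulation, in which C-acylation of the silyl enol ether by malonyl dichloride is followed by O-acylation of the new enol to close ring C; aryl silyl ethers tolerate the brief cold exposure to HCl.

Step 3
Reactants: 5 2,2,6-trimethyl-4H-1,3-dioxin-4-one
Product: 6 2,2-dimethyl-4-oxo-4H-1,3-dioxine-6-carbaldehyde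
Conditions: SeO2 (1.2 equiv), 1,4-dioxane, 80 °C
Reagents that add atoms: selenium dioxide, O=[Se]=O
Why: Riley oxidation of the vinylogous methyl group of the β-alkoxy enoate, run below the temperature at which the dioxinone loses acetone.

Step 4
Reactants: 4 ring C pyranone; 6 dioxinone aldehyde
Product: 8 6-[3,4-bis(TBSO)phenyl]-3-[(2,2-dimethyl-4-oxo-4H-1,3-dioxin-6-yl)methyl]-4-hydroxy-2H-pyran-2-one, via alkylidene pyrandione 7 (not isolated)
Conditions: diethyl 1,4-dihydro-2,6-dimethylpyridine-3,5-dicarboxylate (1.1 equiv), L-proline (10 mol%), CH2Cl2, 23 °C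
Reagents that add atoms: none
Why: Organocatalytic three-component reductive alkylation (Knoevenagel condensation, then conjugate hydride transfer from the Hantzsch ester) alkylates C-3 of the 1,3-dicarbonyl cleanly and avoids the O-alkylation seen with halides.

Step 5
Reactants: 9 3,4-dihydroxybenzaldehyde
Product: 10 3,4-bis(TBSO)benzaldehyde
Conditions: TBSCl (2.4 equiv), imidazole (5 equiv), DMF, 23 °C
Reagents that add atoms: tert-butyldimethylsilyl chloride, CC(C)(C)[Si](C)(C)Cl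
Why: Standard Corey silylation of phenols.

Step 6
Reactants: 10 3,4-bis(TBSO)benzaldehyde
Product: 11 [3,4-bis(TBSO)phenyl]methanol
Conditions: NaBH4, MeOH–THF, 0 °C, 20 min
Reagents that add atoms: none
Why: Borohydride reduction of an aryl aldehyde; the aryl silyl ethers survive the short cold exposure.

Step 7
Reactants: 8 C-3 alkylated pyranone; 11 benzyl alcohol
Product: 12 4-{[3,4-bis(TBSO)phenyl]methoxy}-6-[3,4-bis(TBSO)phenyl]-3-[(2,2-dimethyl-4-oxo-4H-1,3-dioxin-6-yl)methyl]-2H-pyran-2-one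
Conditions: PPh3, DIAD, THF, 0 → 23 °C
Reagents that add atoms: none
Why: Mitsunobu etherification, in which the acidic enol OH (pKa about 5) of the 4-hydroxy-2-pyranone is alkylated at O-4 by the activated primary benzylic alcohol.

Step 8
Reactants: 12 benzyl ether
Product: 13 4-{[3,4-bis(TBSO)phenyl]methoxy}-6-[3,4-bis(TBSO)phenyl]-3-[diazo(2,2-dimethyl-4-oxo-4H-1,3-dioxin-6-yl)methyl]-2H-pyran-2-one
Conditions: p-ABSA (1.5 equiv), DBU (1.5 equiv), MeCN, 0 °C, dark; short SiO2 plug, used at once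
Reagents that add atoms: 4-acetamidobenzenesulfonyl azide, CC(=O)Nc1ccc(cc1)S(=O)(=O)N=[N+]=[N-]
Why: Regitz diazo transfer; the methylene lies between the pyranone and C-6 of the dioxinone (the position deprotonated in dioxinone dienolate chemistry), so DBU gives enough carbanion to capture the sulfonyl azide and form a vinylogous diazo ester.

Step 9
Reactants: 14 trimethylsilyl acetate
Product: 15 1,1-bis(trimethylsilyloxy)ethene
Conditions: LiN(iPr)2, THF, −78 °C; Me3SiCl, −78 → 23 °C; distillation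
Reagents that add atoms: chlorotrimethylsilane, C[Si](C)(C)Cl
Why: O-silylation of the silyl ester enolate (Ainsworth ketene bis-silyl acetal synthesis).

Step 10
Reactants: 13 diazo compound; 15 ketene bis-silyl acetal
Product: 19 (2R,3S)-2,6-bis[3,4-bis(TBSO)phenyl]-3-(4-hydroxy-2-oxo-2H-pyran-6-yl)-2,3-dihydro-4H-furo[3,2-c]pyran-4-one, via cis-dihydrofuran dioxinone 16 (not isolated), via acylketene 17 (not isolated), via silyloxypyranone 18 (not isolated)
Conditions: Rh2(PTAD)4 [dirhodium tetrakis((1-adamantyl)(N-phthalimido)acetate)] (1 mol%, the enantiomer that gives (2R,3S)-16), toluene, 4 Å MS, slow addition of 13, −20 → 23 °C, 2 h; then 15 (5 equiv), 110 °C, 1 h; then MeOH, 23 °C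
Reagents that add atoms: none
Why: Proposed new method: the dirhodium carbene from 13 can reach only the CH2 of the 4-O-benzyl ether through a five-membered transition state, and this 1,5-C–H insertion into an electron-rich benzylic ether C–H is the known enantioselective, kinetically cis-selective route to 2,3-disubstituted 2,3-dihydrobenzofurans with chiral dirhodium tetracarboxylates (the catalyst selects one enantiotopic hydrogen and so sets C-2 and C-3 together as cis, here 2R,3S), after which warming the same solution triggers the known retro-[4+2] loss of acetone from the dioxinone to acylketene 17, whose hetero-Diels–Alder reaction with ketene acetal 15 and loss of silanol builds ring A under neutral, base-free conditions that leave the epimerisable cis centres untouched; the closest known reactions are donor-type carbene C–H insertion into benzyl ethers and acylketene [4+2] cycloadditions with enol ethers and ketene acetals to pyranones.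

Step 11
Reactants: 19 tetrakis-TBS ether
Product: 20 (2R,3S)-2,6-bis(3,4-dihydroxyphenyl)-3-(4-hydroxy-2-oxo-2H-pyran-6-yl)-2,3-dihydro-4H-furo[3,2-c]pyran-4-one
Conditions: KHF2 (10 equiv), MeOH–THF 1:1, 23 °C; work-up and chromatography at pH 4–5
Reagents that add atoms: none
Why: Fluoride-mediated desilylation with KHF2 in methanol cleaves aryl silyl ethers under weakly acidic conditions, avoiding the base-induced ring opening and re-closure (E1cB or quinone methide) that would epimerise the cis-dihydrofuran to trans.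

**Compound list**
1 | 1-(3,4-dihydroxyphenyl)ethan-1-one (3',4'-dihydroxyacetophenone) | CC(=O)c1ccc(O)c(O)c1 | starting material
2 | tert-butyl{[1-(3,4-bis(TBSO)phenyl)ethenyl]oxy}dimethylsilane | C=C(O[Si](C)(C)C(C)(C)C)c1ccc(O[Si](C)(C)C(C)(C)C)c(O[Si](C)(C)C(C)(C)C)c1 | intermediate
3 | malonyl dichloride (propanedioyl dichloride) | O=C(Cl)CC(=O)Cl | starting material
4 | 6-[3,4-bis(TBSO)phenyl]-4-hydroxy-2H-pyran-2-one (ring C) | O=c1cc(O)cc(-c2ccc(O[Si](C)(C)C(C)(C)C)c(O[Si](C)(C)C(C)(C)C)c2)o1 | intermediate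
5 | 2,2,6-trimethyl-4H-1,3-dioxin-4-one | CC1=CC(=O)OC(C)(C)O1 | starting material
6 | 2,2-dimethyl-4-oxo-4H-1,3-dioxine-6-carbaldehyde | O=CC1=CC(=O)OC(C)(C)O1 | intermediate
7 | 6-[3,4-bis(TBSO)phenyl]-3-[(2,2-dimethyl-4-oxo-4H-1,3-dioxin-6-yl)methylidene]-2H-pyran-2,4(3H)-dione (Knoevenagel adduct, alkene geometry not defined, not isolated) | O=C1OC(c2ccc(O[Si](C)(C)C(C)(C)C)c(O[Si](C)(C)C(C)(C)C)c2)=CC(=O)C1=CC1=CC(=O)OC(C)(C)O1 | intermediate
8 | 6-[3,4-bis(TBSO)phenyl]-3-[(2,2-dimethyl-4-oxo-4H-1,3-dioxin-6-yl)methyl]-4-hydroxy-2H-pyran-2-one | O=c1oc(-c2ccc(O[Si](C)(C)C(C)(C)C)c(O[Si](C)(C)C(C)(C)C)c2)cc(O)c1CC1=CC(=O)OC(C)(C)O1 | intermediate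
9 | 3,4-dihydroxybenzaldehyde | O=Cc1ccc(O)c(O)c1 | starting material
10 | 3,4-bis(TBSO)benzaldehyde | O=Cc1ccc(O[Si](C)(C)C(C)(C)C)c(O[Si](C)(C)C(C)(C)C)c1 | intermediate
11 | [3,4-bis(TBSO)phenyl]methanol | OCc1ccc(O[Si](C)(C)C(C)(C)C)c(O[Si](C)(C)C(C)(C)C)c1 | intermediate
12 | 4-{[3,4-bis(TBSO)phenyl]methoxy}-6-[3,4-bis(TBSO)phenyl]-3-[(2,2-dimethyl-4-oxo-4H-1,3-dioxin-6-yl)methyl]-2H-pyran-2-one | O=c1oc(-c2ccc(O[Si](C)(C)C(C)(C)C)c(O[Si](C)(C)C(C)(C)C)c2)cc(OCc2ccc(O[Si](C)(C)C(C)(C)C)c(O[Si](C)(C)C(C)(C)C)c2)c1CC1=CC(=O)OC(C)(C)O1 | intermediate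
13 | 4-{[3,4-bis(TBSO)phenyl]methoxy}-6-[3,4-bis(TBSO)phenyl]-3-[diazo(2,2-dimethyl-4-oxo-4H-1,3-dioxin-6-yl)methyl]-2H-pyran-2-one | O=c1oc(-c2ccc(O[Si](C)(C)C(C)(C)C)c(O[Si](C)(C)C(C)(C)C)c2)cc(OCc2ccc(O[Si](C)(C)C(C)(C)C)c(O[Si](C)(C)C(C)(C)C)c2)c1C(=[N+]=[N-])C1=CC(=O)OC(C)(C)O1 | intermediate
14 | trimethylsilyl acetate | CC(=O)O[Si](C)(C)C | starting material
15 | 1,1-bis(trimethylsilyloxy)ethene (ketene bis(trimethylsilyl) acetal) | C=C(O[Si](C)(C)C)O[Si](C)(C)C | intermediate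
16 | (2R,3S)-2,6-bis[3,4-bis(TBSO)phenyl]-3-(2,2-dimethyl-4-oxo-4H-1,3-dioxin-6-yl)-2,3-dihydro-4H-furo[3,2-c]pyran-4-one (cis, not isolated) | CC1(C)OC(=O)C=C(O1)[C@H]1c2c(cc(-c3ccc(O[Si](C)(C)C(C)(C)C)c(O[Si](C)(C)C(C)(C)C)c3)oc2=O)O[C@H]1c1ccc(O[Si](C)(C)C(C)(C)C)c(O[Si](C)(C)C(C)(C)C)c1 | intermediate
17 | 3-{(2R,3S)-2,6-bis[3,4-bis(TBSO)phenyl]-4-oxo-2,3-dihydro-4H-furo[3,2-c]pyran-3-yl}-3-oxoprop-1-en-1-one (acylketene, not isolated) | O=C=CC(=O)[C@H]1c2c(cc(-c3ccc(O[Si](C)(C)C(C)(C)C)c(O[Si](C)(C)C(C)(C)C)c3)oc2=O)O[C@H]1c1ccc(O[Si](C)(C)C(C)(C)C)c(O[Si](C)(C)C(C)(C)C)c1 | intermediate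
18 | (2R,3S)-2,6-bis[3,4-bis(TBSO)phenyl]-3-[4-oxo-6-(trimethylsilyloxy)-4H-pyran-2-yl]-2,3-dihydro-4H-furo[3,2-c]pyran-4-one (not isolated) | C[Si](C)(C)OC1=CC(=O)C=C(O1)[C@H]1c2c(cc(-c3ccc(O[Si](C)(C)C(C)(C)C)c(O[Si](C)(C)C(C)(C)C)c3)oc2=O)O[C@H]1c1ccc(O[Si](C)(C)C(C)(C)C)c(O[Si](C)(C)C(C)(C)C)c1 | intermediate
19 | (2R,3S)-2,6-bis[3,4-bis(TBSO)phenyl]-3-(4-hydroxy-2-oxo-2H-pyran-6-yl)-2,3-dihydro-4H-furo[3,2-c]pyran-4-one | O=c1cc(O)cc([C@H]2c3c(cc(-c4ccc(O[Si](C)(C)C(C)(C)C)c(O[Si](C)(C)C(C)(C)C)c4)oc3=O)O[C@H]2c2ccc(O[Si](C)(C)C(C)(C)C)c(O[Si](C)(C)C(C)(C)C)c2)o1 | intermediate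
20 | (2R,3S)-2,6-bis(3,4-dihydroxyphenyl)-3-(4-hydroxy-2-oxo-2H-pyran-6-yl)-2,3-dihydro-4H-furo[3,2-c]pyran-4-one (CNP0224684.1; 2-aryl and 3-pyranonyl cis) | O=c1cc(O)cc([C@H]2c3c(cc(-c4ccc(O)c(O)c4)oc3=O)O[C@H]2c2ccc(O)c(O)c2)o1 | target

**Totals**
Total step count: 11. Longest linear sequence: 7 (steps 1, 2, 4, 7, 8, 10, 11).

**Steps most likely to fail, with fallbacks**

Step 10 is the weakest point. Diazo compound 13 is a vinylogous diazo ester that can cyclise to a pyrazole or dimerise. The cis centres and the acylketene must also survive 110 °C, and capture of 17 by 15 is intermolecular. The fallback builds ring A before any stereocentre exists, so the chiral material never sees heat. Setting out from 12, heating with 15 in toluene at 110 °C and methanol work-up gives the achiral 4-{[3,4-bis(TBSO)phenyl]methoxy}-6-[3,4-bis(TBSO)phenyl]-3-[(4-hydroxy-2-oxo-2H-pyran-6-yl)methyl]-2H-pyran-2-one F1. TIPSOTf with 2,6-lutidine then gives its ring A triisopropylsilyl ether F2, and p-ABSA with DBU gives the corresponding diazo compound F3. The chiral dirhodium catalyst of step 10 (the enantiomer that delivers F4) at −20 → 23 °C closes ring B alone to the cis (2R,3S) ring A triisopropylsilyl ether of compound 19 F4. KHF2 in MeOH (conditions of step 11) removes all five silyl groups, and the route is re-joined at 20.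

Step 8 may fail because the methylene of 12 is only weakly acidic, so diazo transfer with an amidine base may stall, and DBU may attack the aryl silyl ethers on long exposure. The fallback replaces diazo transfer by irreversible metalation, electrophilic azidation and azide-to-diazo conversion. Setting out from 12, LiN(SiMe3)2 in THF at −78 °C followed by 2,4,6-triisopropylbenzenesulfonyl azide and an acetic acid quench gives 3-[azido(2,2-dimethyl-4-oxo-4H-1,3-dioxin-6-yl)methyl]-4-{[3,4-bis(TBSO)phenyl]methoxy}-6-[3,4-bis(TBSO)phenyl]-2H-pyran-2-one F5. N-succinimidyl 3-(diphenylphosphino)propanoate in wet THF converts the azide into an acyl triazene, which fragments with mild base to the diazo compound, re-joining the route at 13.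

Step 3 may fail because the Riley oxidation competes with thermal opening of the dioxinone, and aldehyde 6 is a reactive vinylogous formyl ester. The fallback avoids 6 and the reductive alkylation, and forms the C-3–CH2 bond by cross-coupling. Setting out from 4, Mitsunobu etherification with 11 gives 4-{[3,4-bis(TBSO)phenyl]methoxy}-6-[3,4-bis(TBSO)phenyl]-2H-pyran-2-one F6, and NBS in MeCN brominates C-3 to give the 3-bromo derivative of that ether F7. Separately 5 is converted with LiN(iPr)2 and Me3SiCl into trimethyl[(2,2-dimethyl-6-methylidene-6H-1,3-dioxin-4-yl)oxy]silane F8. Pd(dba)2 (zerovalent palladium) with P(t-Bu)3 and ZnF2 in DMF at 80 °C couples F7 with the γ-carbon of F8 and re-joins the route at 12, bypassing steps 3 and 4.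

Further compounds
F1 | step 10 | 4-{[3,4-bis(TBSO)phenyl]methoxy}-6-[3,4-bis(TBSO)phenyl]-3-[(4-hydroxy-2-oxo-2H-pyran-6-yl)methyl]-2H-pyran-2-one | O=c1oc(-c2ccc(O[Si](C)(C)C(C)(C)C)c(O[Si](C)(C)C(C)(C)C)c2)cc(OCc2ccc(O[Si](C)(C)C(C)(C)C)c(O[Si](C)(C)C(C)(C)C)c2)c1Cc1cc(O)cc(=O)o1
F2 | step 10 | 4-{[3,4-bis(TBSO)phenyl]methoxy}-6-[3,4-bis(TBSO)phenyl]-3-({2-oxo-4-[(triisopropylsilyl)oxy]-2H-pyran-6-yl}methyl)-2H-pyran-2-one | O=c1oc(-c2ccc(O[Si](C)(C)C(C)(C)C)c(O[Si](C)(C)C(C)(C)C)c2)cc(OCc2ccc(O[Si](C)(C)C(C)(C)C)c(O[Si](C)(C)C(C)(C)C)c2)c1Cc1cc(O[Si](C(C)C)(C(C)C)C(C)C)cc(=O)o1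
F3 | step 10 | 4-{[3,4-bis(TBSO)phenyl]methoxy}-6-[3,4-bis(TBSO)phenyl]-3-(diazo{2-oxo-4-[(triisopropylsilyl)oxy]-2H-pyran-6-yl}methyl)-2H-pyran-2-one | O=c1oc(-c2ccc(O[Si](C)(C)C(C)(C)C)c(O[Si](C)(C)C(C)(C)C)c2)cc(OCc2ccc(O[Si](C)(C)C(C)(C)C)c(O[Si](C)(C)C(C)(C)C)c2)c1C(=[N+]=[N-])c1cc(O[Si](C(C)C)(C(C)C)C(C)C)cc(=O)o1
F4 | step 10 | (2R,3S)-2,6-bis[3,4-bis(TBSO)phenyl]-3-{2-oxo-4-[(triisopropylsilyl)oxy]-2H-pyran-6-yl}-2,3-dihydro-4H-furo[3,2-c]pyran-4-one | O=c1cc(O[Si](C(C)C)(C(C)C)C(C)C)cc([C@H]2c3c(cc(-c4ccc(O[Si](C)(C)C(C)(C)C)c(O[Si](C)(C)C(C)(C)C)c4)oc3=O)O[C@H]2c2ccc(O[Si](C)(C)C(C)(C)C)c(O[Si](C)(C)C(C)(C)C)c2)o1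
F5 | step 8 | 3-[azido(2,2-dimethyl-4-oxo-4H-1,3-dioxin-6-yl)methyl]-4-{[3,4-bis(TBSO)phenyl]methoxy}-6-[3,4-bis(TBSO)phenyl]-2H-pyran-2-one (racemic) | O=c1oc(-c2ccc(O[Si](C)(C)C(C)(C)C)c(O[Si](C)(C)C(C)(C)C)c2)cc(OCc2ccc(O[Si](C)(C)C(C)(C)C)c(O[Si](C)(C)C(C)(C)C)c2)c1C(N=[N+]=[N-])C1=CC(=O)OC(C)(C)O1
F6 | step 3 | 4-{[3,4-bis(TBSO)phenyl]methoxy}-6-[3,4-bis(TBSO)phenyl]-2H-pyran-2-one | O=c1cc(OCc2ccc(O[Si](C)(C)C(C)(C)C)c(O[Si](C)(C)C(C)(C)C)c2)cc(-c2ccc(O[Si](C)(C)C(C)(C)C)c(O[Si](C)(C)C(C)(C)C)c2)o1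
F7 | step 3 | 3-bromo-4-{[3,4-bis(TBSO)phenyl]methoxy}-6-[3,4-bis(TBSO)phenyl]-2H-pyran-2-one | O=c1oc(-c2ccc(O[Si](C)(C)C(C)(C)C)c(O[Si](C)(C)C(C)(C)C)c2)cc(OCc2ccc(O[Si](C)(C)C(C)(C)C)c(O[Si](C)(C)C(C)(C)C)c2)c1Br
F8 | step 3 | trimethyl[(2,2-dimethyl-6-methylidene-6H-1,3-dioxin-4-yl)oxy]silane | C=C1C=C(O[Si](C)(C)C)OC(C)(C)O1
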